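## Retrosynthetic overview

1. The target acid comes from silyl ether and ester cleavage of a (2E)-enoate, made by E1cB dehydration of a β-hydroxy ester. That β-hydroxy ester is formed by the key intermolecular aldol addition of the lithium enolate of methyl 6-methylhept-5-enoate to a chromene-bearing (E)-4-methylhept-4-enal (Cα–Cβ bond of the acid).
2. The aldehyde comes from an allylic bromide plus LiCH2CN and nitrile reduction; the bromide comes from an (E)-allylic alcohol made by a stabilised Wittig reaction on a chromenylpropanal.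
3. The 2H-chromene comes from DDQ dehydrogenation of an (R)-chroman-2-propanoate, itself from the (R)-chroman-2-carbaldehyde by Wittig reaction and hydrogenation.
4. The quaternary C2 is set by Sharpless epoxidation of an aryl-ethyl (E)-3-methyl allylic alcohol, followed by 6-exo opening of the epoxide by the phenol with inversion.
5. Rings: the arene is bought (2,3-dimethylhydroquinone). The pyran ring is closed first as a dihydrocoumarin, opened to an alkynyl phenol, closed again as the chroman, and dehydrogenated last.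

Assumption: the SMILES encodes the (S)-2H-chromene with a (2E,6E) side chain; lactol 10 and the aldol-stage compounds 32 and 33 (new centres destroyed in step 24) are carried as stereoisomer mixtures.

Abbreviations: TBS = tert-butyldimethylsilyl, Bn = benzyl, Ms = methanesulfonyl, DDQ = 2,3-dichloro-5,6-dicyano-1,4-benzoquinone, DBU = 1,8-diazabicyclo[5.4.0]undec-7-ene, CSA = camphor-10-sulfonic acid.

## Route

Step 1
Reactants: 1 dimethyl malonate; 2 5-bromo-2-methylpent-2-ene
Product: 4 dimethyl 2-(4-methylpent-3-en-1-yl)malonate, via sodium dimethyl malonate 3 (not isolated)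
Conditions: 1 (2 equiv), NaH, THF/DMF, 0 °C; then 2, 0 to 50 °C
Reagents that add atoms: none
Why: Malonic ester alkylation, in which the soft sodium enolate displaces the primary bromide by SN2 and excess malonate suppresses dialkylation.

Step 2
Reactants: 4 dimethyl 2-(4-methylpent-3-en-1-yl)malonate
Product: 5 methyl 6-methylhept-5-enoate
Conditions: LiCl, H2O, DMSO, 150 °C
Reagents that add atoms: none
Why: Krapcho dealkoxycarbonylation, in which chloride demethylates one ester and the carboxylate loses CO2, leaving the mono-ester and the trisubstituted alkene untouched.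

Step 3
Reactants: 6 2,3-dimethylhydroquinone; 7 acrylic acid
Product: 8 6-hydroxy-7,8-dimethylchroman-2-one
Conditions: CH3SO3H (0.2 equiv), toluene, reflux, Dean–Stark
Reagents that add atoms: none
Why: Acid-catalysed Friedel–Crafts hydroarylation of the acrylate ortho to a hydroxyl followed by lactonisation gives the dihydrocoumarin and thereby tells the two phenols of the symmetric hydroquinone apart.

Step 4
Reactants: 8 6-hydroxy-7,8-dimethylchroman-2-one
Product: 9 6-(benzyloxy)-7,8-dimethylchroman-2-one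
Conditions: BnBr, K2CO3, acetone, reflux
Reagents that add atoms: benzyl bromide BrCc1ccccc1
Why: Williamson etherification of the only free phenol installs a group that survives until the hydrogenation in step 13.

Step 5
Reactants: 9 6-(benzyloxy)-7,8-dimethylchroman-2-one
Product: 10 6-(benzyloxy)-7,8-dimethylchroman-2-ol
Conditions: iBu2AlH (1.1 equiv), CH2Cl2, −78 °C; aq. KNaC4H4O6
Reagents that add atoms: none
Why: Partial hydride reduction of the aryl lactone stops at the aluminium hemiacetal at −78 °C and gives the lactol on work-up.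

Step 6
Reactants: 10 6-(benzyloxy)-7,8-dimethylchroman-2-ol
Product: 11 4-(benzyloxy)-2-(but-3-yn-1-yl)-5,6-dimethylphenol
Conditions: dimethyl (1-diazo-2-oxopropyl)phosphonate, K2CO3, MeOH, 0 °C to rt
Reagents that add atoms: dimethyl (1-diazo-2-oxopropyl)phosphonate COP(=O)(OC)C(=[N+]=[N-])C(C)=O
Why: Ohira–Bestmann (Seyferth–Gilbert) homologation acts on the open hydroxy-aldehyde form of the lactol and turns CHO into a terminal alkyne while freeing the phenol.

Step 7
Reactants: 11 4-(benzyloxy)-2-(but-3-yn-1-yl)-5,6-dimethylphenol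
Product: 12 [4-(benzyloxy)-2-(but-3-yn-1-yl)-5,6-dimethylphenoxy](tert-butyl)dimethylsilane
Conditions: TBSOTf, 2,6-lutidine, CH2Cl2, 0 °C
Reagents that add atoms: tert-butyldimethylsilyl trifluoromethanesulfonate CC(C)(C)[Si](C)(C)OS(=O)(=O)C(F)(F)F
Why: Silylation of the hindered phenol with the silyl triflate masks it so that it cannot bind titanium in the epoxidation.

Step 8
Reactants: 12 [4-(benzyloxy)-2-(but-3-yn-1-yl)-5,6-dimethylphenoxy](tert-butyl)dimethylsilane
Product: 15 (E)-5-[5-(benzyloxy)-2-(TBSO)-3,4-dimethylphenyl]-3-methylpent-2-en-1-ol, via alkenyldimethylalane 13 (not isolated), via lithium alkenyl(butyl)dimethylaluminate 14 (not isolated)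
Conditions: AlMe3 (3 equiv), Cp2ZrCl2 (0.25 equiv), CH2Cl2, 0 °C to rt; evaporate, THF/hexane, nBuLi, −78 °C; (CH2O)n, −78 °C to rt
Reagents that add atoms: trimethylaluminium C[Al](C)C; paraformaldehyde (formaldehyde unit) C=O
Why: Negishi zirconium-catalysed carboalumination adds methyl and aluminium syn across the alkyne with methyl on the internal carbon, and hydroxymethylation of the aluminate proceeds with retention, so the allylic alcohol is (E) by mechanism.

Step 9
Reactants: 15 (E)-5-[5-(benzyloxy)-2-(TBSO)-3,4-dimethylphenyl]-3-methylpent-2-en-1-ol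
Product: 16 [(2S,3S)-3-{2-[5-(benzyloxy)-2-(TBSO)-3,4-dimethylphenyl]ethyl}-3-methyloxiran-2-yl]methanol
Conditions: Ti(OiPr)4 (10 mol %), L-(+)-diethyl tartrate (12 mol %), tBuOOH, 4 Å MS, CH2Cl2, −20 °C
Reagents that add atoms: tert-butyl hydroperoxide CC(C)(C)OO
Why: Katsuki–Sharpless asymmetric epoxidation with L-(+)-tartrate gives the (2S,3S)-epoxide from this geraniol-type (E)-allylic alcohol (as it does from geraniol), fixing the carbon that becomes C2 of the chroman.

Step 10
Reactants: 16 [(2S,3S)-3-{2-[5-(benzyloxy)-2-(TBSO)-3,4-dimethylphenyl]ethyl}-3-methyloxiran-2-yl]methanol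
Product: 18 (S)-1-[(R)-6-(benzyloxy)-2,7,8-trimethylchroman-2-yl]ethane-1,2-diol, via epoxy phenol 17 (not isolated)
Conditions: Bu4NF, AcOH, THF, 0 °C; then CSA (10 mol %), CH2Cl2, 0 °C
Reagents that add atoms: none
Why: Fluoride frees the phenol, which under acid opens the epoxide 6-exo at the tertiary carbon with inversion (intramolecular SN2-type epoxide opening) to give the (R)-chroman, the carbinol centre staying untouched.

Step 11
Reactants: 18 (S)-1-[(R)-6-(benzyloxy)-2,7,8-trimethylchroman-2-yl]ethane-1,2-diol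
Product: 19 (R)-6-(benzyloxy)-2,7,8-trimethylchroman-2-carbaldehyde
Conditions: NaIO4, THF/H2O, 0 °C to rt
Reagents that add atoms: none
Why: Malaprade glycol cleavage removes the terminal carbon, and the aldehyde has no α-hydrogen so the quaternary centre cannot epimerise.

Step 12
Reactants: 19 (R)-6-(benzyloxy)-2,7,8-trimethylchroman-2-carbaldehyde
Product: 20 ethyl (E)-3-[(R)-6-(benzyloxy)-2,7,8-trimethylchroman-2-yl]acrylate
Conditions: Ph3P=CHCO2Et, toluene, 80 °C
Reagents that add atoms: ethyl (triphenylphosphoranylidene)acetate CCOC(=O)C=P(c1ccccc1)(c1ccccc1)c1ccccc1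
Why: Wittig olefination with a stabilised ylide extends the hindered aldehyde by two carbons, and the alkene geometry is irrelevant because it is reduced next.

Step 13
Reactants: 20 ethyl (E)-3-[(R)-6-(benzyloxy)-2,7,8-trimethylchroman-2-yl]acrylate
Product: 21 ethyl 3-[(R)-6-hydroxy-2,7,8-trimethylchroman-2-yl]propanoate
Conditions: H2 (1 atm), Pd/C, EtOH/EtOAc, rt
Reagents that add atoms: none
Why: Catalytic hydrogenation saturates the enoate and hydrogenolyses the benzyl ether in one operation, before any other alkene is present.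

Step 14
Reactants: 21 ethyl 3-[(R)-6-hydroxy-2,7,8-trimethylchroman-2-yl]propanoate
Product: 22 ethyl 3-[(R)-6-(TBSO)-2,7,8-trimethylchroman-2-yl]propanoate
Conditions: TBSCl, imidazole, DMF, rt
Reagents that add atoms: tert-butyldimethylsilyl chloride CC(C)(C)[Si](C)(C)Cl
Why: Silylation of the phenol installs the protecting group that is carried to the end and removed with fluoride.

Step 15
Reactants: 22 ethyl 3-[(R)-6-(TBSO)-2,7,8-trimethylchroman-2-yl]propanoate
Product: 23 ethyl 3-[(S)-6-(TBSO)-2,7,8-trimethyl-2H-chromen-2-yl]propanoate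
Conditions: DDQ (1.3 equiv), 1,4-dioxane, 80 °C, dark
Reagents that add atoms: none
Why: Dehydrogenation by DDQ abstracts hydride from benzylic C4 (cation stabilised through the ring oxygen) and a proton from C3, giving the 2H-chromene without touching C2, whose label changes from R to S only because C3 now outranks the side chain.

Step 16
Reactants: 23 ethyl 3-[(S)-6-(TBSO)-2,7,8-trimethyl-2H-chromen-2-yl]propanoate
Product: 24 3-[(S)-6-(TBSO)-2,7,8-trimethyl-2H-chromen-2-yl]propanal
Conditions: iBu2AlH (1.05 equiv), CH2Cl2, −78 °C; MeOH, then aq. KNaC4H4O6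
Reagents that add atoms: none
Why: Partial ester reduction at −78 °C stops at the aluminium hemiacetal, which releases the aldehyde on work-up.

Step 17
Reactants: 24 3-[(S)-6-(TBSO)-2,7,8-trimethyl-2H-chromen-2-yl]propanal
Product: 25 ethyl (E)-2-methyl-5-[(S)-6-(TBSO)-2,7,8-trimethyl-2H-chromen-2-yl]pent-2-enoate
Conditions: Ph3P=C(CH3)CO2Et, CH2Cl2, rt
Reagents that add atoms: ethyl 2-(triphenylphosphoranylidene)propanoate CCOC(=O)C(C)=P(c1ccccc1)(c1ccccc1)c1ccccc1
Why: Wittig olefination with an α-methyl stabilised ylide gives the (E)-trisubstituted enoate with high selectivity at room temperature, which spares the heat-sensitive chromene.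

Step 18
Reactants: 25 ethyl (E)-2-methyl-5-[(S)-6-(TBSO)-2,7,8-trimethyl-2H-chromen-2-yl]pent-2-enoate
Product: 26 (E)-2-methyl-5-[(S)-6-(TBSO)-2,7,8-trimethyl-2H-chromen-2-yl]pent-2-en-1-ol
Conditions: iBu2AlH (2.5 equiv), CH2Cl2, −78 to 0 °C
Reagents that add atoms: none
Why: 1,2-Reduction of the enoate gives the allylic alcohol with the alkene geometry retained.

Step 19
Reactants: 26 (E)-2-methyl-5-[(S)-6-(TBSO)-2,7,8-trimethyl-2H-chromen-2-yl]pent-2-en-1-ol
Product: 27 (S)-2-[(E)-5-bromo-4-methylpent-3-en-1-yl]-6-(TBSO)-2,7,8-trimethyl-2H-chromene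
Conditions: CBr4, PPh3, CH2Cl2, 0 °C
Reagents that add atoms: carbon tetrabromide BrC(Br)(Br)Br
Why: Appel bromination converts the primary allylic alcohol under neutral conditions by SN2 on the alkoxyphosphonium ion, without allylic transposition.

Step 20
Reactants: 27 (S)-2-[(E)-5-bromo-4-methylpent-3-en-1-yl]-6-(TBSO)-2,7,8-trimethyl-2H-chromene
Product: 28 (E)-4-methyl-7-[(S)-6-(TBSO)-2,7,8-trimethyl-2H-chromen-2-yl]hept-4-enenitrile
Conditions: MeCN (5 equiv), LiN(iPr)2 (4.5 equiv), THF, −78 °C; then 27, −78 to −30 °C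
Reagents that add atoms: acetonitrile CC#N
Why: SN2 alkylation of lithioacetonitrile by the primary allylic bromide adds the two missing carbons, and excess anion limits dialkylation.

Step 21
Reactants: 28 (E)-4-methyl-7-[(S)-6-(TBSO)-2,7,8-trimethyl-2H-chromen-2-yl]hept-4-enenitrile
Product: 30 (E)-4-methyl-7-[(S)-6-(TBSO)-2,7,8-trimethyl-2H-chromen-2-yl]hept-4-enal, via N-aluminio imine 29 (not isolated)
Conditions: iBu2AlH (1.3 equiv), CH2Cl2, −78 °C; then aq. citric acid (pH 4), 0 °C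
Reagents that add atoms: water O
Why: Hydride reduction of the nitrile stops at the N-aluminio imine, which mild aqueous acid hydrolyses to the aldehyde without over-reduction.

Step 22
Reactants: 5 methyl 6-methylhept-5-enoate; 30 (E)-4-methyl-7-[(S)-6-(TBSO)-2,7,8-trimethyl-2H-chromen-2-yl]hept-4-enal
Product: 32 methyl (E)-3-hydroxy-6-methyl-2-(4-methylpent-3-en-1-yl)-9-[(S)-6-(TBSO)-2,7,8-trimethyl-2H-chromen-2-yl]non-6-enoate, via lithium ester enolate 31 (not isolated)
Conditions: 5 (1.2 equiv), LiN(iPr)2 (1.15 equiv), THF, −78 °C; then 30, −78 °C; AcOH/THF quench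
Reagents that add atoms: none
Why: Directed (crossed) aldol addition, in which the preformed lithium ester enolate adds to the aldehyde at −78 °C faster than it enolises it, joins the two fragments at Cα–Cβ of the future acid; the two new centres are removed in step 24.

Step 23
Reactants: 32 methyl (E)-3-hydroxy-6-methyl-2-(4-methylpent-3-en-1-yl)-9-[(S)-6-(TBSO)-2,7,8-trimethyl-2H-chromen-2-yl]non-6-enoate
Product: 33 methyl (E)-6-methyl-2-(4-methylpent-3-en-1-yl)-3-(methylsulfonyloxy)-9-[(S)-6-(TBSO)-2,7,8-trimethyl-2H-chromen-2-yl]non-6-enoate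
Conditions: MsCl, Et3N, CH2Cl2, 0 °C
Reagents that add atoms: methanesulfonyl chloride CS(=O)(=O)Cl
Why: Mesylation turns the β-hydroxyl into a leaving group under conditions that leave the chromene and silyl ether alone.

Step 24
Reactants: 33 methyl (E)-6-methyl-2-(4-methylpent-3-en-1-yl)-3-(methylsulfonyloxy)-9-[(S)-6-(TBSO)-2,7,8-trimethyl-2H-chromen-2-yl]non-6-enoate
Product: 34 methyl (2E,6E)-6-methyl-2-(4-methylpent-3-en-1-yl)-9-[(S)-6-(TBSO)-2,7,8-trimethyl-2H-chromen-2-yl]nona-2,6-dienoate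
Conditions: DBU (3 equiv), toluene, rt
Reagents that add atoms: none
Why: E1cB elimination through the ester enolate converges both diastereomers on the thermodynamically preferred (E)-enoate, with the ester trans to the chain as in tiglates.

Step 25
Reactants: 34 methyl (2E,6E)-6-methyl-2-(4-methylpent-3-en-1-yl)-9-[(S)-6-(TBSO)-2,7,8-trimethyl-2H-chromen-2-yl]nona-2,6-dienoate
Product: 35 methyl (2E,6E)-9-[(S)-6-hydroxy-2,7,8-trimethyl-2H-chromen-2-yl]-6-methyl-2-(4-methylpent-3-en-1-yl)nona-2,6-dienoate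
Conditions: Bu4NF, AcOH, THF, 0 °C
Reagents that add atoms: none
Why: Fluoride-mediated desilylation cleaves the aryl silyl ether, the acetic acid buffer keeping the electron-rich phenoxide from oxidising.

Step 26
Reactants: 35 methyl (2E,6E)-9-[(S)-6-hydroxy-2,7,8-trimethyl-2H-chromen-2-yl]-6-methyl-2-(4-methylpent-3-en-1-yl)nona-2,6-dienoate
Product: 36 (2E,6E)-9-[(S)-6-hydroxy-2,7,8-trimethyl-2H-chromen-2-yl]-6-methyl-2-(4-methylpent-3-en-1-yl)nona-2,6-dienoic acid
Conditions: LiOH·H2O (6 equiv), THF/MeOH/H2O, argon, 40 °C; then 1 M HCl to pH 4, 0 °C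
Reagents that add atoms: lithium hydroxide [Li+].[OH-]
Why: Saponification of the methyl ester under argon and careful acidification gives the acid without affecting the alkene geometries or C2.

## Compound list

1 | dimethyl malonate | COC(=O)CC(=O)OC | starting material
2 | 5-bromo-2-methylpent-2-ene | CC(C)=CCCBr | starting material
3 | sodium dimethyl malonate | [Na+].COC(=O)[CH-]C(=O)OC | intermediate
4 | dimethyl 2-(4-methylpent-3-en-1-yl)malonate | COC(=O)C(CCC=C(C)C)C(=O)OC | intermediate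
5 | methyl 6-methylhept-5-enoate | COC(=O)CCCC=C(C)C | intermediate
6 | 2,3-dimethylhydroquinone (2,3-dimethylbenzene-1,4-diol) | Cc1c(C)c(O)ccc1O | starting material
7 | acrylic acid | C=CC(=O)O | starting material
8 | 6-hydroxy-7,8-dimethylchroman-2-one | O=C1CCc2cc(O)c(C)c(C)c2O1 | intermediate
9 | 6-(benzyloxy)-7,8-dimethylchroman-2-one | O=C1CCc2cc(OCc3ccccc3)c(C)c(C)c2O1 | intermediate
10 | 6-(benzyloxy)-7,8-dimethylchroman-2-ol (lactol, racemic hemiacetal carbon) | OC1CCc2cc(OCc3ccccc3)c(C)c(C)c2O1 | intermediate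
11 | 4-(benzyloxy)-2-(but-3-yn-1-yl)-5,6-dimethylphenol | C#CCCc1cc(OCc2ccccc2)c(C)c(C)c1O | intermediate
12 | [4-(benzyloxy)-2-(but-3-yn-1-yl)-5,6-dimethylphenoxy](tert-butyl)dimethylsilane | C#CCCc1cc(OCc2ccccc2)c(C)c(C)c1O[Si](C)(C)C(C)(C)C | intermediate
13 | {(E)-4-[5-(benzyloxy)-2-(TBSO)-3,4-dimethylphenyl]-2-methylbut-1-en-1-yl}dimethylalane | C[Al](C)/C=C(\C)CCc1cc(OCc2ccccc2)c(C)c(C)c1O[Si](C)(C)C(C)(C)C | intermediate
14 | lithium butyl{(E)-4-[5-(benzyloxy)-2-(TBSO)-3,4-dimethylphenyl]-2-methylbut-1-en-1-yl}dimethylaluminate | [Li+].CCCC[Al-](C)(C)/C=C(\C)CCc1cc(OCc2ccccc2)c(C)c(C)c1O[Si](C)(C)C(C)(C)C | intermediate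
15 | (E)-5-[5-(benzyloxy)-2-(TBSO)-3,4-dimethylphenyl]-3-methylpent-2-en-1-ol | OC/C=C(\C)CCc1cc(OCc2ccccc2)c(C)c(C)c1O[Si](C)(C)C(C)(C)C | intermediate
16 | [(2S,3S)-3-{2-[5-(benzyloxy)-2-(TBSO)-3,4-dimethylphenyl]ethyl}-3-methyloxiran-2-yl]methanol | OC[C@@H]1O[C@@]1(C)CCc1cc(OCc2ccccc2)c(C)c(C)c1O[Si](C)(C)C(C)(C)C | intermediate
17 | 4-(benzyloxy)-2-{2-[(2S,3S)-3-(hydroxymethyl)-2-methyloxiran-2-yl]ethyl}-5,6-dimethylphenol | OC[C@@H]1O[C@@]1(C)CCc1cc(OCc2ccccc2)c(C)c(C)c1O | intermediate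
18 | (S)-1-[(R)-6-(benzyloxy)-2,7,8-trimethylchroman-2-yl]ethane-1,2-diol | OC[C@H](O)[C@@]1(C)CCc2cc(OCc3ccccc3)c(C)c(C)c2O1 | intermediate
19 | (R)-6-(benzyloxy)-2,7,8-trimethylchroman-2-carbaldehyde | O=C[C@@]1(C)CCc2cc(OCc3ccccc3)c(C)c(C)c2O1 | intermediate
20 | ethyl (E)-3-[(R)-6-(benzyloxy)-2,7,8-trimethylchroman-2-yl]acrylate | CCOC(=O)/C=C/[C@@]1(C)CCc2cc(OCc3ccccc3)c(C)c(C)c2O1 | intermediate
21 | ethyl 3-[(R)-6-hydroxy-2,7,8-trimethylchroman-2-yl]propanoate | CCOC(=O)CC[C@@]1(C)CCc2cc(O)c(C)c(C)c2O1 | intermediate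
22 | ethyl 3-[(R)-6-(TBSO)-2,7,8-trimethylchroman-2-yl]propanoate | CCOC(=O)CC[C@@]1(C)CCc2cc(O[Si](C)(C)C(C)(C)C)c(C)c(C)c2O1 | intermediate
23 | ethyl 3-[(S)-6-(TBSO)-2,7,8-trimethyl-2H-chromen-2-yl]propanoate | CCOC(=O)CC[C@@]1(C)C=Cc2cc(O[Si](C)(C)C(C)(C)C)c(C)c(C)c2O1 | intermediate
24 | 3-[(S)-6-(TBSO)-2,7,8-trimethyl-2H-chromen-2-yl]propanal | O=CCC[C@@]1(C)C=Cc2cc(O[Si](C)(C)C(C)(C)C)c(C)c(C)c2O1 | intermediate
25 | ethyl (E)-2-methyl-5-[(S)-6-(TBSO)-2,7,8-trimethyl-2H-chromen-2-yl]pent-2-enoate | CCOC(=O)/C(C)=C/CC[C@@]1(C)C=Cc2cc(O[Si](C)(C)C(C)(C)C)c(C)c(C)c2O1 | intermediate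
26 | (E)-2-methyl-5-[(S)-6-(TBSO)-2,7,8-trimethyl-2H-chromen-2-yl]pent-2-en-1-ol | OC/C(C)=C/CC[C@@]1(C)C=Cc2cc(O[Si](C)(C)C(C)(C)C)c(C)c(C)c2O1 | intermediate
27 | (S)-2-[(E)-5-bromo-4-methylpent-3-en-1-yl]-6-(TBSO)-2,7,8-trimethyl-2H-chromene | BrC/C(C)=C/CC[C@@]1(C)C=Cc2cc(O[Si](C)(C)C(C)(C)C)c(C)c(C)c2O1 | intermediate
28 | (E)-4-methyl-7-[(S)-6-(TBSO)-2,7,8-trimethyl-2H-chromen-2-yl]hept-4-enenitrile | N#CCC/C(C)=C/CC[C@@]1(C)C=Cc2cc(O[Si](C)(C)C(C)(C)C)c(C)c(C)c2O1 | intermediate
29 | (E)-N-(diisobutylalumanyl)-4-methyl-7-[(S)-6-(TBSO)-2,7,8-trimethyl-2H-chromen-2-yl]hept-4-en-1-imine | CC(C)C[Al](CC(C)C)N=CCC/C(C)=C/CC[C@@]1(C)C=Cc2cc(O[Si](C)(C)C(C)(C)C)c(C)c(C)c2O1 | intermediate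
30 | (E)-4-methyl-7-[(S)-6-(TBSO)-2,7,8-trimethyl-2H-chromen-2-yl]hept-4-enal | O=CCC/C(C)=C/CC[C@@]1(C)C=Cc2cc(O[Si](C)(C)C(C)(C)C)c(C)c(C)c2O1 | intermediate
31 | lithium (Z)-1-methoxy-6-methylhepta-1,5-dien-1-olate (enolate of 5, OLi trans to the chain) | [Li+].CO/C([O-])=C\CCC=C(C)C | intermediate
32 | methyl (E)-3-hydroxy-6-methyl-2-(4-methylpent-3-en-1-yl)-9-[(S)-6-(TBSO)-2,7,8-trimethyl-2H-chromen-2-yl]non-6-enoate (C2/C3 epimer mixture) | COC(=O)C(CCC=C(C)C)C(O)CC/C(C)=C/CC[C@@]1(C)C=Cc2cc(O[Si](C)(C)C(C)(C)C)c(C)c(C)c2O1 | intermediate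
33 | methyl (E)-6-methyl-2-(4-methylpent-3-en-1-yl)-3-(methylsulfonyloxy)-9-[(S)-6-(TBSO)-2,7,8-trimethyl-2H-chromen-2-yl]non-6-enoate (C2/C3 epimer mixture) | COC(=O)C(CCC=C(C)C)C(OS(C)(=O)=O)CC/C(C)=C/CC[C@@]1(C)C=Cc2cc(O[Si](C)(C)C(C)(C)C)c(C)c(C)c2O1 | intermediate
34 | methyl (2E,6E)-6-methyl-2-(4-methylpent-3-en-1-yl)-9-[(S)-6-(TBSO)-2,7,8-trimethyl-2H-chromen-2-yl]nona-2,6-dienoate | CC(C)=CCC/C(=C\CC/C(C)=C/CC[C@@]1(C)C=Cc2cc(O[Si](C)(C)C(C)(C)C)c(C)c(C)c2O1)C(=O)OC | intermediate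
35 | methyl (2E,6E)-9-[(S)-6-hydroxy-2,7,8-trimethyl-2H-chromen-2-yl]-6-methyl-2-(4-methylpent-3-en-1-yl)nona-2,6-dienoate | CC(C)=CCC/C(=C\CC/C(C)=C/CC[C@@]1(C)C=Cc2cc(O)c(C)c(C)c2O1)C(=O)OC | intermediate
36 | (2E,6E)-9-[(S)-6-hydroxy-2,7,8-trimethyl-2H-chromen-2-yl]-6-methyl-2-(4-methylpent-3-en-1-yl)nona-2,6-dienoic acid | CC(C)=CCC/C(=C\CC/C(C)=C/CC[C@@]1(C)C=Cc2cc(O)c(C)c(C)c2O1)C(=O)O | target

## Step count and weak points

Total steps: 26. Longest linear sequence: 24 (steps 3 to 26, from 2,3-dimethylhydroquinone); the ester 5 is made in 2 steps and joins at step 22.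

The three steps most likely to fail:

Step 8 (one-pot carboalumination and hydroxymethylation). Trapping the aluminate with paraformaldehyde can be capricious on a substrate this functionalised. The fallback sets out from 12 and comes back at 15. After the same carboalumination, alane 13 is not converted into the aluminate but acylated directly with ethyl chloroformate (CH2Cl2, 0 °C to rt) to give ethyl (E)-5-[5-(benzyloxy)-2-(TBSO)-3,4-dimethylphenyl]-3-methylpent-2-enoate F1. This ester is isolated and reduced with iBu2AlH (CH2Cl2, −78 °C) to 15. C1 thus enters as an acyl carbon and is reduced afterwards instead of being delivered as formaldehyde.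

Step 15 (DDQ dehydrogenation). The electron-rich silyl ether may be over-oxidised or attacked at the aryl methyl groups, and 2H-chromenes can lose optical purity by thermal or photochemical electrocyclic ring opening, so all later steps are kept at or below 40 °C and out of strong light. The fallback sets out from 21 and comes back at 23, replacing hydride abstraction by radical bromination and elimination on a less electron-rich ring.
- Acetylation (Ac2O, pyridine) gives ethyl 3-[(R)-6-acetoxy-2,7,8-trimethylchroman-2-yl]propanoate F2.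
- NBS with catalytic AIBN (PhCF3, 75 °C) brominates the only secondary benzylic position to give ethyl 3-[(2S)-6-acetoxy-4-bromo-2,7,8-trimethylchroman-2-yl]propanoate F3 (both C4 epimers).
- DBU (THF, rt) eliminates HBr to give ethyl 3-[(S)-6-acetoxy-2,7,8-trimethyl-2H-chromen-2-yl]propanoate F4.
- K2CO3 in EtOH removes the acetate to give ethyl 3-[(S)-6-hydroxy-2,7,8-trimethyl-2H-chromen-2-yl]propanoate F5, and TBSCl/imidazole returns to 23.

Step 24 (E1cB elimination). The risk is incomplete (E)-selectivity at the new trisubstituted enoate. The fallback sets out from 33 and comes back at 34 and keeps the aldol union. If the elimination gives a significant share of methyl (2Z,6E)-6-methyl-2-(4-methylpent-3-en-1-yl)-9-[(S)-6-(TBSO)-2,7,8-trimethyl-2H-chromen-2-yl]nona-2,6-dienoate F6, the crude mixture is not separated. It is treated with catalytic PhSLi (PhSH and nBuLi, 10 mol %, THF, 0 °C to rt). Reversible thia-Michael addition and elimination equilibrates F6 to the more stable (2E)-ester 34 without touching the isolated alkenes or C2.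

Further compounds

F1 | step 8 | ethyl (E)-5-[5-(benzyloxy)-2-(TBSO)-3,4-dimethylphenyl]-3-methylpent-2-enoate | CCOC(=O)/C=C(\C)CCc1cc(OCc2ccccc2)c(C)c(C)c1O[Si](C)(C)C(C)(C)C
F2 | step 15 | ethyl 3-[(R)-6-acetoxy-2,7,8-trimethylchroman-2-yl]propanoate | CCOC(=O)CC[C@@]1(C)CCc2cc(OC(C)=O)c(C)c(C)c2O1
F3 | step 15 | ethyl 3-[(2S)-6-acetoxy-4-bromo-2,7,8-trimethylchroman-2-yl]propanoate (C4 epimers) | CCOC(=O)CC[C@@]1(C)CC(Br)c2cc(OC(C)=O)c(C)c(C)c2O1
F4 | step 15 | ethyl 3-[(S)-6-acetoxy-2,7,8-trimethyl-2H-chromen-2-yl]propanoate | CCOC(=O)CC[C@@]1(C)C=Cc2cc(OC(C)=O)c(C)c(C)c2O1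
F5 | step 15 | ethyl 3-[(S)-6-hydroxy-2,7,8-trimethyl-2H-chromen-2-yl]propanoate | CCOC(=O)CC[C@@]1(C)C=Cc2cc(O)c(C)c(C)c2O1
F6 | step 24 | methyl (2Z,6E)-6-methyl-2-(4-methylpent-3-en-1-yl)-9-[(S)-6-(TBSO)-2,7,8-trimethyl-2H-chromen-2-yl]nona-2,6-dienoate | CC(C)=CCC/C(=C/CC/C(C)=C/CC[C@@]1(C)C=Cc2cc(O[Si](C)(C)C(C)(C)C)c(C)c(C)c2O1)C(=O)OC
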